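The 27-membered lactone ring is cut at C2–C3 and C10–C11, so that its C3–C10 octamethylene segment is recognised as cis-cyclooctene, C1–C2 as an acrylate and C11–C26 with the ring oxygen as heptadec-16-en-1-ol. One ruthenium-catalysed cascade of ring-opening, cross and ring-closing metathesis should insert the eight-membered carbocycle into the acyclic ester, forging both C=C bonds and the macrocycle while expelling ethylene. The precursor is heptadec-16-en-1-yl acrylate, reached in two steps by a copper-catalysed Grignard coupling and an acylation; hydrogenation of the dienolide finishes the target. All risk sits in the insertion step.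

Key step: step 3

Remark: locants C1–C26 are those of the target lactone (C1 the carbonyl carbon, C26 the oxygen-bearing carbon); in step 3 ruthenium-bound alkylidenes are treated as states of the catalyst, so only the metal-free ring-opened triene is numbered as an intermediate.

Step 1
Reactants: 1 11-bromoundec-1-ene; 2 6-bromohexan-1-ol
Product: 5 heptadec-16-en-1-ol, via undec-10-en-1-ylmagnesium bromide 3 (not isolated), via bromomagnesium 6-bromohexan-1-olate 4 (not isolated)
Conditions: 1 (2.4 equiv), Mg, THF, 40 °C; then added to 2, Li2CuCl4 (3 mol%), THF, −40 °C to rt; aqueous NH4Cl
Reagents that add atoms: none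
Why: Insertion of Mg into the C–Br bond of 1 gives Grignard reagent 3, one equivalent of which only deprotonates 2 to alkoxide 4 (released as undec-1-ene) while a second equivalent displaces the primary bromide of 4 in a Li2CuCl4-catalysed Kochi-type alkyl–alkyl cross-coupling that does not touch the terminal alkene, and aqueous work-up frees the alcohol.

Step 2
Reactants: 5 heptadec-16-en-1-ol; 6 acryloyl chloride
Product: 7 heptadec-16-en-1-yl acrylate (heptadec-16-en-1-yl prop-2-enoate)
Conditions: 6 (1.3 equiv), Et3N (1.6 equiv), BHT (trace), CH2Cl2, 0 °C to rt
Reagents that add atoms: none
Why: O-Acylation of the unhindered primary alcohol by the acid chloride with Et3N as HCl scavenger (nucleophilic acyl substitution of the Schotten–Baumann type) should be fast at 0 °C, the distant terminal alkene is a spectator, and the trace of BHT guards the acrylate against radical polymerisation.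

Step 3
Reactants: 7 heptadec-16-en-1-yl acrylate; 8 cis-cyclooctene
Product: 10 (2E)-hexacosa-2,10-dien-26-olide (C10=C11 as E/Z mixture), via pentacosa-16,24-dien-1-yl acrylate 9 (not isolated)
Conditions: 8 (1.3 equiv, charged at the start), second-generation Grubbs catalyst RuCl2(=CHPh)(H2IMes)(PCy3) (2 × 2.5 mol%), 1,4-benzoquinone (10 mol%), CH2Cl2 (3 mM in 7), reflux, slow Ar purge, 16 h; then ethyl vinyl ether
Reagents that add atoms: none
Why: The benzylidene should exchange first at the unhindered, electron-rich terminal alkene of 7, and the resulting C11 alkylidene opens strained cis-cyclooctene by [2+2] cycloaddition and cycloreversion, forming C10=C11 and placing ruthenium on C3 (triene 9, the ring-opening cross-metathesis product, is the metal-free resting form of this chain). The C3 alkylidene then adds to the acrylate terminus and cycloreverts, forming the conjugated C2=C3 bond, closing the ring and releasing ethylene, which the argon stream removes. The closest known reaction type is ring-expansion metathesis, in which a cycloalkene is inserted into an acrylate-terminated acyclic diene by a ring-opening, cross and ring-closing cascade. The 27-membered ring is closed by ring-closing metathesis at C2=C3, a strain-free macrocyclisation favoured over chain growth by the 3 mM dilution. No stereocentre is created; the enoate should be E by thermodynamic preference and the C10=C11 geometry is erased in step 4. The selectivity needed is insertion of exactly one cyclooctene: the acrylate neither initiates nor homodimerises readily and so acts as an essentially irreversible cap, cyclooctene present from the start intercepts the C11 alkylidene before it can close directly onto the acrylate, and the isolated alkenes of over-inserted chains stay metathesis-active, so back-biting at high dilution should trim them to the smallest strain-free ring.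

Step 4
Reactants: 10 (2E)-hexacosa-2,10-dien-26-olide
Product: 11 26-hexacosanolide (oxacycloheptacosan-2-one)
Conditions: H2 (1 atm), 10% Pd/C, EtOAc, rt
Reagents that add atoms: none
Why: Heterogeneous catalytic hydrogenation over Pd/C should saturate the conjugated C2=C3 and the isolated C10=C11 alkene alike, the lactone has no allylic or benzylic C–O bond open to hydrogenolysis, and no stereocentre is present or created.

Compound list
1 | 11-bromoundec-1-ene | C=CCCCCCCCCCBr | starting material
2 | 6-bromohexan-1-ol | OCCCCCCBr | starting material
3 | undec-10-en-1-ylmagnesium bromide | C=CCCCCCCCCC[Mg]Br | intermediate (not isolated)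
4 | bromomagnesium 6-bromohexan-1-olate | Br[Mg]OCCCCCCBr | intermediate (not isolated)
5 | heptadec-16-en-1-ol | OCCCCCCCCCCCCCCCC=C | intermediate
6 | acryloyl chloride (prop-2-enoyl chloride) | C=CC(=O)Cl | starting material
7 | heptadec-16-en-1-yl acrylate | C=CC(=O)OCCCCCCCCCCCCCCCC=C | intermediate
8 | cis-cyclooctene | C1CCC/C=C\CC1 | starting material
9 | pentacosa-16,24-dien-1-yl acrylate (C16=C17 E/Z mixture) | C=CC(=O)OCCCCCCCCCCCCCCCC=CCCCCCCC=C | intermediate (not isolated)
10 | (2E)-hexacosa-2,10-dien-26-olide, 27-membered lactone, C10=C11 E/Z mixture | O=C1/C=C/CCCCCCC=CCCCCCCCCCCCCCCCO1 | intermediate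
11 | 26-hexacosanolide (oxacycloheptacosan-2-one) | O=C1CCCCCCCCCCCCCCCCCCCCCCCCCO1 | target

Total step count: 4
Longest linear sequence: 4 steps (1 → 5 → 7 → 10 → 11)

Steps most likely to fail

Step 3. The number of cyclooctene units taken up may not be one. Ring closure of the C11 alkylidene onto its own acrylate before insertion is irreversible and gives the ring contracted by eight carbons. Repeated insertion or ring-opening polymerisation of cyclooctene, and head-to-tail oligomerisation of 7, give larger rings and chains. Ruthenium hydride formed by catalyst decay may also move the alkenes along the chain and shift the ring size by single carbons, which the benzoquinone is meant to suppress. The wrong-sized lactones differ from 10 by one isolated alkene per cyclooctene unit and should be separable on AgNO3-impregnated silica. The fallback gives up the insertion and makes the same C10=C11 bond by plain ring-closing metathesis of a diene that already holds all 26 ring carbons. It sets out from 5: acylation with undec-10-enoyl chloride (Et3N, catalytic DMAP, CH2Cl2, 0 °C) gives heptadec-16-en-1-yl undec-10-enoate F1. Ring-closing metathesis with the second-generation Grubbs catalyst RuCl2(=CHPh)(H2IMes)(PCy3) (5 mol%) in refluxing CH2Cl2 at 2 mM should give hexacos-10-en-26-olide F2 as an E/Z mixture. Hydrogenation under the conditions of step 4 comes back to the route at 11.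

Step 1. The bromomagnesium alkoxide 4 may aggregate or precipitate and couple slowly, so that homocoupling of 3 and reduction or elimination of the bromide take over. The fallback masks the hydroxyl. It sets out from 2: 3,4-dihydro-2H-pyran with PPTS in CH2Cl2 gives 2-[(6-bromohexyl)oxy]oxane F3. Coupling with 1.3 equiv of 3 under Li2CuCl4 (3 mol%) in THF gives 2-(heptadec-16-en-1-yloxy)oxane F4. PPTS in MeOH at 50 °C removes the acetal and comes back to the route at 5.

Step 2. Conjugate addition of chloride or of the amine to the acrylate as it forms, and radical polymerisation on concentration, may erode the ester. The fallback introduces the acrylate in masked form. It sets out from 5: 3-bromopropanoyl chloride and pyridine in CH2Cl2 at 0 °C give heptadec-16-en-1-yl 3-bromopropanoate F5. Et3N in CH2Cl2 at rt then eliminates HBr and comes back to the route at 7.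

Further compounds
F1 | step 3 | heptadec-16-en-1-yl undec-10-enoate | C=CCCCCCCCCC(=O)OCCCCCCCCCCCCCCCC=C
F2 | step 3 | hexacos-10-en-26-olide (E/Z mixture) | O=C1CCCCCCCCC=CCCCCCCCCCCCCCCCO1
F3 | step 1 | 2-[(6-bromohexyl)oxy]oxane (racemic) | BrCCCCCCOC1CCCCO1
F4 | step 1 | 2-(heptadec-16-en-1-yloxy)oxane (racemic) | C=CCCCCCCCCCCCCCCCOC1CCCCO1
F5 | step 2 | heptadec-16-en-1-yl 3-bromopropanoate | BrCCC(=O)OCCCCCCCCCCCCCCCC=C
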